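The L of the east run cannot all have come from the J charged. In the east run J is 20.1% of the charge, yet L reads 23.9% at 6.00 h, more than that, so X must pass into J. Nor can charge vanish, though X, D and L together read 25.9% there. D falls as X goes, so we let D take a second G and become an unread product, Q.

the same everywhere: X 0.51 M; J 0.128 M

|  | G | remark | time |
|---|---|---|---|
| south-east | 0.31 M | run made earlier |  |
| east | 1.2 M | run made earlier |  |
| flask | 0.612 M |  | 8.0 h |

| run | time / h | D / % | L / % | X / % |
|---|---|---|---|---|
| south-east | 0.417 | 19.0 | 7.1 | 61.2 |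
| south-east | 1.33 | 21.4 | 9.3 | 52.0 |
| south-east | 2.50 | 22.5 | 9.7 | 51.7 |
| south-east | 4.00 | 23.4 | 9.9 | 50.5 |
| south-east | 5.00 | 21.8 | 9.6 | 49.5 |
| south-east | 6.00 | 22.6 | 10.6 | 47.7 |
| east | 1.00 | 11.9 | 22.4 | 5.8 |
| east | 2.00 | 5.4 | 22.9 | 1.7 |
| east | 3.00 | 2.2 | 23.2 | 1.1 |
| east | 4.00 | 2.9 | 23.1 | 0.3 |
| east | 5.00 | 0.7 | 23.8 | 0 |
| east | 6.00 | 1.6 | 23.9 | 0.4 |

(scatter of a reading: 0.5 percentage points)

Our measure is the G ration, the G charged as a fraction of the X and J together charged: 95.9% in this flask, 48.6% in the south-east run. When G is spent, the ration equals D + L + 2Q. This flask looks contradictory: its ration of 95.9% comes close to the whole charge, yet we expect part of the charge to be left over once G is spent.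

We take the south-east readings at 2.50 h as standing after G's end, which gives Q 8.19% and L per D plus Q of 0.316. We assume for this flask that this ratio holds and that D stays at its south-east reading. The ration then gives Q 28.6%, L 16.2% and 32.7% left over. The contradiction clears: in our reckoning for this flask Q takes 57.2% of the charge in G, more than D and L together, and G is the limiting reagent here. Our share of D is 58.2%.

1. share of D in D plus L at 30 s
2. share of D in D plus L at 15 min
3. share of D in D plus L at 8.0 h
4. which of D and L there is more of at 8.0 h

- the earlier runs were read with a standard deviation of 0.5 percentage points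

The forecast gives 74%, 69% and 53%, with D ahead, below our share at the end, and says "The D-consumption rate is uncertain, because the two runs disagree".

The flask gives 61.5%, 68.3% and 59.9%, with D at 24.7% and L at 16.5%.

    G + D → Q (k = 0.110 /M/min)
    2 X → E (k = 5.10 × 10⁻⁴ /M/min)
    G + J → L (k = 0.240 /M/min)
    X + G → D (k = 0.0780 /M/min)
    X ⇌ J (K = 0.100, k = 0.130 /min)

In this flask G stands at 0% at 8.00 h, and D + L + 2Q comes to 95.9% against the ration of 95.9%. The neighbour with 1.5 M of G has a ration of 235%. Its L of 23.5% and Q of 76.2% take 176%, which leaves 25.1% of its G by the ration. The neighbour ends with 25% of its G left, X at 0% and D at 0%.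

All runs were generated by integration for an exercise.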